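**Retrosynthetic overview**
- The acid comes from its tert-butyl ester, and the ring carbinol from a hydroxyl-directed reduction of one ketone of an epoxy-enedione on the face of the oxirane oxygen.
- The epoxy-enedione comes from a bromo epoxy ketal by Suzuki coupling (heptenyl C–C bond), desilylation and ketal hydrolysis.
- Key disconnection: the oxirane (both carbons, one quaternary) from an achiral para-quinone monoketal by a new catalytic enantioselective nucleophilic epoxidation.
- The quinone monoketal comes from a pentasubstituted para-methoxyphenol by oxidative dearomatisation; its side chain is built by Claisen rearrangement and cross-metathesis on a brominated 5-hydroxy-2-methoxybenzaldehyde.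
- Ring order: the carbocycle is the benzene ring of the starting aldehyde (dearomatised in step 7); the oxirane is the only ring built (step 8).

Assumption: 5-hydroxy-2-methoxybenzaldehyde, allyl bromide, tert-butyl methacrylate and (E)-hept-1-enylboronic acid are taken as catalogue compounds.

**Step 1**
Reactants: 1 5-hydroxy-2-methoxybenzaldehyde
Product: 2 2-bromo-3-hydroxy-6-methoxybenzaldehyde
Conditions: Br2 (1.05 equiv), NaOAc, AcOH, 23 °C
Reagents that add atoms: bromine, BrBr
Why: Electrophilic aromatic bromination: the phenol directs ortho and, with the para position blocked by OMe, bromine enters the site flanked by OH and CHO, the same site selectivity that isovanillin shows under these buffered conditions.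

**Step 2**
Reactants: 2 2-bromo-3-hydroxy-6-methoxybenzaldehyde; 3 allyl bromide
Product: 4 3-(allyloxy)-2-bromo-6-methoxybenzaldehyde
Conditions: K2CO3, DMF, 23 °C
Reagents that add atoms: none
Why: Williamson ether synthesis: the phenoxide displaces bromide from the allylic halide by SN2 and the aldehyde is untouched by K2CO3.

**Step 3**
Reactants: 4 3-(allyloxy)-2-bromo-6-methoxybenzaldehyde
Product: 5 [3-(allyloxy)-2-bromo-6-methoxyphenyl]methanol
Conditions: NaBH4, MeOH, 0 °C
Reagents that add atoms: none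
Why: Borohydride reduction of the aldehyde to the benzylic alcohol; the aryl bromide and allyl ether are inert.

**Step 4**
Reactants: 5 [3-(allyloxy)-2-bromo-6-methoxyphenyl]methanol
Product: 6 {[3-(allyloxy)-2-bromo-6-methoxyphenyl]methoxy}(tert-butyl)dimethylsilane
Conditions: TBSCl, imidazole, DMF, 23 °C
Reagents that add atoms: tert-butyldimethylsilyl chloride (TBSCl), CC(C)(C)[Si](C)(C)Cl
Why: Imidazole-promoted silyl ether formation masks the primary alcohol for the thermal, oxidative and basic steps ahead.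

**Step 5**
Reactants: 6 {[3-(allyloxy)-2-bromo-6-methoxyphenyl]methoxy}(tert-butyl)dimethylsilane
Product: 8 2-allyl-6-bromo-5-{[(tert-butyldimethylsilyl)oxy]methyl}-4-methoxyphenol, via Claisen ortho-dienone 7 (not isolated)
Conditions: N,N-diethylaniline, 190 °C
Reagents that add atoms: none
Why: Aromatic Claisen rearrangement: the [3,3]-sigmatropic shift can only reach the one free ortho carbon (the other is blocked by Br, the para position by OMe) and dienone 7 tautomerises to the phenol.

**Step 6**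
Reactants: 8 2-allyl-6-bromo-5-{[(tert-butyldimethylsilyl)oxy]methyl}-4-methoxyphenol; 9 tert-butyl methacrylate
Product: 10 tert-butyl (E)-4-(3-bromo-4-{[(tert-butyldimethylsilyl)oxy]methyl}-2-hydroxy-5-methoxyphenyl)-2-methylbut-2-enoate
Conditions: second-generation Hoveyda–Grubbs catalyst RuCl2(H2IMes)(=CH-C6H4-2-OiPr) (5 mol%), 9 (10 equiv), CH2Cl2, 40 °C
Reagents that add atoms: none
Why: Olefin cross-metathesis of a terminal alkene with a 1,1-disubstituted acrylate that does not homodimerise gives the thermodynamically favoured (E)-trisubstituted enoate; no stereocentre is formed.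

**Step 7**
Reactants: 10 tert-butyl (E)-4-(3-bromo-4-{[(tert-butyldimethylsilyl)oxy]methyl}-2-hydroxy-5-methoxyphenyl)-2-methylbut-2-enoate
Product: 11 tert-butyl (E)-4-(5-bromo-4-{[(tert-butyldimethylsilyl)oxy]methyl}-3,3-dimethoxy-6-oxocyclohexa-1,4-dien-1-yl)-2-methylbut-2-enoate
Conditions: PhI(OAc)2 (1.1 equiv), MeOH, 0 °C
Reagents that add atoms: methanol, CO
Why: Oxidative dearomatisation of a para-methoxyphenol by a trivalent iodine oxidant: methanol is captured at the para carbon to give the achiral para-quinone monoketal.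

**Step 8**
Reactants: 11 tert-butyl (E)-4-(5-bromo-4-{[(tert-butyldimethylsilyl)oxy]methyl}-3,3-dimethoxy-6-oxocyclohexa-1,4-dien-1-yl)-2-methylbut-2-enoate
Product: 12 tert-butyl (E)-4-[(1S,6R)-3-bromo-4-{[(tert-butyldimethylsilyl)oxy]methyl}-5,5-dimethoxy-2-oxo-7-oxabicyclo[4.1.0]hept-3-en-1-yl]-2-methylbut-2-enoate
Conditions: ammonium–urea salt Q (10 mol%, pseudoenantiomer matched to the required 1S,6R configuration), cumene hydroperoxide (1.5 equiv), 50% aq K2CO3, toluene, −20 °C
Reagents that add atoms: cumene hydroperoxide, CC(C)(OO)c1ccccc1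
Why: Proposed new method: a catalytic enantioselective Weitz–Scheffer epoxidation of a fully substituted para-quinone monoketal under bifunctional phase-transfer catalysis, with Q = N-[3,5-bis(trifluoromethyl)benzyl]-9-deoxy-9-epi-9-{3-[3,5-bis(trifluoromethyl)phenyl]ureido}quinidinium or -quininium bromide, as required; mechanistic reasoning: the ammonium ion carries cumylperoxide into toluene as a tight chiral ion pair while the two urea N–H bonds hold the ketone oxygen, the peroxide adds in conjugate fashion on the Re face of the only unsubstituted β-carbon (the ring CH; the β-carbon of the bromo enone is fully substituted and flanked by the ketal, and the tiglate-type ester is inert), and the enolate then closes onto the proximal peroxide oxygen with loss of cumyl oxide, so both C–O bonds form on one face and the ring CH carbon (6R) and the quaternary carbon (1S) are set together; the closest known reaction types are the cinchona ammonium phase-transfer epoxidation of 2-alkyl-1,4-naphthoquinones and chalcones and the stoichiometric tartrate-mediated nucleophilic epoxidation of quinone monoketals.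

**Step 9**
Reactants: 12 tert-butyl (E)-4-[(1S,6R)-3-bromo-4-{[(tert-butyldimethylsilyl)oxy]methyl}-5,5-dimethoxy-2-oxo-7-oxabicyclo[4.1.0]hept-3-en-1-yl]-2-methylbut-2-enoate; 13 (E)-hept-1-enylboronic acid
Product: 14 tert-butyl (E)-4-[(1S,6R)-4-{[(tert-butyldimethylsilyl)oxy]methyl}-3-[(E)-hept-1-enyl]-5,5-dimethoxy-2-oxo-7-oxabicyclo[4.1.0]hept-3-en-1-yl]-2-methylbut-2-enoate
Conditions: Pd(OAc)2 (5 mol%), SPhos (10 mol%), K3PO4, THF/H2O (10:1), 40 °C
Reagents that add atoms: none
Why: Suzuki–Miyaura coupling: zerovalent palladium inserts into the electron-poor C–Br bond of the α-bromo enone and the (E)-alkenyl group is transferred with retention of geometry, while the epoxy ketone and ketal tolerate aqueous phosphate.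

**Step 10**
Reactants: 14 tert-butyl (E)-4-[(1S,6R)-4-{[(tert-butyldimethylsilyl)oxy]methyl}-3-[(E)-hept-1-enyl]-5,5-dimethoxy-2-oxo-7-oxabicyclo[4.1.0]hept-3-en-1-yl]-2-methylbut-2-enoate
Product: 16 tert-butyl (E)-4-[(1S,6R)-3-[(E)-hept-1-enyl]-4-(hydroxymethyl)-2,5-dioxo-7-oxabicyclo[4.1.0]hept-3-en-1-yl]-2-methylbut-2-enoate, via hydroxymethyl dimethyl ketal 15 (not isolated)
Conditions: 48% aq HF, MeCN, 0 → 23 °C
Reagents that add atoms: water, O
Why: Acidic fluoride first cleaves the primary silyl ether (15) and then hydrolyses the dimethyl ketal to the enedione; the electron-poor α,β-epoxy ketone and the tert-butyl ester are stable to dilute aqueous HF and the two stereocentres are untouched.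

**Step 11**
Reactants: 16 tert-butyl (E)-4-[(1S,6R)-3-[(E)-hept-1-enyl]-4-(hydroxymethyl)-2,5-dioxo-7-oxabicyclo[4.1.0]hept-3-en-1-yl]-2-methylbut-2-enoate
Product: 17 tert-butyl (E)-4-[(1S,5R,6S)-3-[(E)-hept-1-enyl]-5-hydroxy-4-(hydroxymethyl)-2-oxo-7-oxabicyclo[4.1.0]hept-3-en-1-yl]-2-methylbut-2-enoate
Conditions: iBu2AlH (3 equiv), THF, −78 °C; then aq potassium sodium tartrate
Reagents that add atoms: none
Why: Hydroxyl-directed 1,2-reduction with a Lewis-acidic hydride: the alkoxyalane formed at the C4 hydroxymethyl group chelates the neighbouring C5 carbonyl, which is also the less hindered one (C2 is flanked by the quaternary C1 and the heptenyl-bearing C3), and hydride is delivered on the face of the oxirane oxygen (aluminium coordination to that oxygen, the opposite face being screened by the side chain on C1), which sets C5 as R with the hydroxyl trans to the oxirane.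

**Step 12**
Reactants: 17 tert-butyl (E)-4-[(1S,5R,6S)-3-[(E)-hept-1-enyl]-5-hydroxy-4-(hydroxymethyl)-2-oxo-7-oxabicyclo[4.1.0]hept-3-en-1-yl]-2-methylbut-2-enoate
Product: 18 (E)-4-[(1S,5R,6S)-3-[(E)-hept-1-enyl]-5-hydroxy-4-(hydroxymethyl)-2-oxo-7-oxabicyclo[4.1.0]hept-3-en-1-yl]-2-methylbut-2-enoic acid
Conditions: CF3CO2H/CH2Cl2 (1:4), 0 °C; aq NaHCO3 work-up, then acidify to pH 3
Reagents that add atoms: none
Why: Acidolysis of the tert-butyl ester by E1 loss of isobutene leaves the electron-poor epoxy ketone intact, and any transient trifluoroacetates of the alcohols fall off in the bicarbonate work-up.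

**Compound list**
1 | 5-hydroxy-2-methoxybenzaldehyde | COc1ccc(O)cc1C=O | starting material
2 | 2-bromo-3-hydroxy-6-methoxybenzaldehyde | COc1ccc(O)c(Br)c1C=O | intermediate
3 | allyl bromide (3-bromoprop-1-ene) | C=CCBr | starting material
4 | 3-(allyloxy)-2-bromo-6-methoxybenzaldehyde | COc1ccc(OCC=C)c(Br)c1C=O | intermediate
5 | [3-(allyloxy)-2-bromo-6-methoxyphenyl]methanol | COc1ccc(OCC=C)c(Br)c1CO | intermediate
6 | {[3-(allyloxy)-2-bromo-6-methoxyphenyl]methoxy}(tert-butyl)dimethylsilane | COc1ccc(OCC=C)c(Br)c1CO[Si](C)(C)C(C)(C)C | intermediate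
7 | 6-allyl-2-bromo-3-{[(tert-butyldimethylsilyl)oxy]methyl}-4-methoxycyclohexa-2,4-dien-1-one (racemic, not isolated) | O=C1C(Br)=C(CO[Si](C)(C)C(C)(C)C)C(OC)=CC1CC=C | intermediate
8 | 2-allyl-6-bromo-5-{[(tert-butyldimethylsilyl)oxy]methyl}-4-methoxyphenol | COc1cc(CC=C)c(O)c(Br)c1CO[Si](C)(C)C(C)(C)C | intermediate
9 | tert-butyl methacrylate | CC(=C)C(=O)OC(C)(C)C | starting material
10 | tert-butyl (E)-4-(3-bromo-4-{[(tert-butyldimethylsilyl)oxy]methyl}-2-hydroxy-5-methoxyphenyl)-2-methylbut-2-enoate | COc1cc(C/C=C(\C)C(=O)OC(C)(C)C)c(O)c(Br)c1CO[Si](C)(C)C(C)(C)C | intermediate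
11 | tert-butyl (E)-4-(5-bromo-4-{[(tert-butyldimethylsilyl)oxy]methyl}-3,3-dimethoxy-6-oxocyclohexa-1,4-dien-1-yl)-2-methylbut-2-enoate | O=C1C(Br)=C(CO[Si](C)(C)C(C)(C)C)C(OC)(OC)C=C1C/C=C(\C)C(=O)OC(C)(C)C | intermediate
12 | tert-butyl (E)-4-[(1S,6R)-3-bromo-4-{[(tert-butyldimethylsilyl)oxy]methyl}-5,5-dimethoxy-2-oxo-7-oxabicyclo[4.1.0]hept-3-en-1-yl]-2-methylbut-2-enoate | BrC1=C(CO[Si](C)(C)C(C)(C)C)C(OC)(OC)[C@@H]2O[C@]2(C/C=C(\C)C(=O)OC(C)(C)C)C1=O | intermediate
13 | (E)-hept-1-enylboronic acid | CCCCC/C=C/B(O)O | starting material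
14 | tert-butyl (E)-4-[(1S,6R)-4-{[(tert-butyldimethylsilyl)oxy]methyl}-3-[(E)-hept-1-enyl]-5,5-dimethoxy-2-oxo-7-oxabicyclo[4.1.0]hept-3-en-1-yl]-2-methylbut-2-enoate | CCCCC/C=C/C1=C(CO[Si](C)(C)C(C)(C)C)C(OC)(OC)[C@@H]2O[C@]2(C/C=C(\C)C(=O)OC(C)(C)C)C1=O | intermediate
15 | tert-butyl (E)-4-[(1S,6R)-3-[(E)-hept-1-enyl]-4-(hydroxymethyl)-5,5-dimethoxy-2-oxo-7-oxabicyclo[4.1.0]hept-3-en-1-yl]-2-methylbut-2-enoate (not isolated) | CCCCC/C=C/C1=C(CO)C(OC)(OC)[C@@H]2O[C@]2(C/C=C(\C)C(=O)OC(C)(C)C)C1=O | intermediate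
16 | tert-butyl (E)-4-[(1S,6R)-3-[(E)-hept-1-enyl]-4-(hydroxymethyl)-2,5-dioxo-7-oxabicyclo[4.1.0]hept-3-en-1-yl]-2-methylbut-2-enoate | CCCCC/C=C/C1=C(CO)C(=O)[C@@H]2O[C@]2(C/C=C(\C)C(=O)OC(C)(C)C)C1=O | intermediate
17 | tert-butyl (E)-4-[(1S,5R,6S)-3-[(E)-hept-1-enyl]-5-hydroxy-4-(hydroxymethyl)-2-oxo-7-oxabicyclo[4.1.0]hept-3-en-1-yl]-2-methylbut-2-enoate | CCCCC/C=C/C1=C(CO)[C@@H](O)[C@@H]2O[C@]2(C/C=C(\C)C(=O)OC(C)(C)C)C1=O | intermediate
18 | (E)-4-[(1S,5R,6S)-3-[(E)-hept-1-enyl]-5-hydroxy-4-(hydroxymethyl)-2-oxo-7-oxabicyclo[4.1.0]hept-3-en-1-yl]-2-methylbut-2-enoic acid | CCCCC/C=C/C1=C(CO)[C@@H](O)[C@@H]2O[C@]2(C/C=C(\C)C(=O)O)C1=O | target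

**Totals**
Total step count: 12. Longest linear sequence: 12 steps (1 to 18).

**Three steps most likely to fail**

Step 8 (the new epoxidation). The risks are low enantioselectivity or an unreactive ion pair; the pseudoenantiomer of Q is chosen so that (1S,6R)-12 is formed. The fallback uses known auxiliary chemistry, sets out from 11 and comes back at 16. Acid-catalysed transketalisation of 11 with (2S,4S)-pentane-2,4-diol (pyridinium p-toluenesulfonate, benzene, 60 °C) gives the chiral spiro-dioxane quinone monoketal F1. Substrate-controlled nucleophilic epoxidation with trityl hydroperoxide and KN(SiMe3)2 in THF at −78 °C gives the (1S,6R)-epoxy ketone F2; here the axial methyl group of the dioxane chair, which sits over the ring CH carbon rather than over the silyloxymethyl-bearing carbon, screens the Si face. Suzuki coupling with 13 under the conditions of step 9 gives the heptenyl diene F3. Finally 48% aqueous HF in MeCN removes the silyl ether and the diol auxiliary and gives 16.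

Step 11 (reduction). The risks are attack at the other carbonyl or on the other face. The fallback corrects the carbinol by inversion, sets out from 14 and comes back at 17. Montmorillonite K10 in CH2Cl2 hydrolyses the ketal but keeps the silyl ether and gives the silyl-protected epoxy-enedione F4. Luche reduction (NaBH4, CeCl3·7H2O, MeOH, −78 °C), in which the external hydride enters anti to the oxirane oxygen, gives the cis epoxy alcohol F5. Mitsunobu inversion with 4-nitrobenzoic acid, PPh3 and diisopropyl azodicarboxylate gives the trans 4-nitrobenzoate F6. K2CO3 in MeOH at 0 °C gives the trans alcohol F7, and HF·pyridine in THF removes the silyl group to give 17.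

Step 6 (cross-metathesis). The risks are allyl-to-propenyl isomerisation and low conversion in forming a trisubstituted alkene next to a free phenol. The fallback sets out from 8 and comes back at 10. Lemieux–Johnson cleavage (K2OsO4·2H2O cat., NaIO4, 2,6-lutidine, dioxane/H2O) gives the arylacetaldehyde as its cyclic lactol F8. Wittig olefination with tert-butyl 2-(triphenylphosphoranylidene)propanoate in toluene at 60 °C opens the lactol and gives the (E)-enoate 10.

**Further compounds**
F1 | step 8 | tert-butyl (E)-4-(5-bromo-4-{[(tert-butyldimethylsilyl)oxy]methyl}-6-oxo-3,3-[(2S,4S)-pentane-2,4-diylbis(oxy)]cyclohexa-1,4-dien-1-yl)-2-methylbut-2-enoate | O=C1C(Br)=C(CO[Si](C)(C)C(C)(C)C)C2(O[C@@H](C)C[C@H](C)O2)C=C1C/C=C(\C)C(=O)OC(C)(C)C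
F2 | step 8 | tert-butyl (E)-4-[(1S,6R)-3-bromo-4-{[(tert-butyldimethylsilyl)oxy]methyl}-2-oxo-5,5-[(2S,4S)-pentane-2,4-diylbis(oxy)]-7-oxabicyclo[4.1.0]hept-3-en-1-yl]-2-methylbut-2-enoate | BrC1=C(CO[Si](C)(C)C(C)(C)C)C3(O[C@@H](C)C[C@H](C)O3)[C@@H]2O[C@]2(C/C=C(\C)C(=O)OC(C)(C)C)C1=O
F3 | step 8 | tert-butyl (E)-4-[(1S,6R)-4-{[(tert-butyldimethylsilyl)oxy]methyl}-3-[(E)-hept-1-enyl]-2-oxo-5,5-[(2S,4S)-pentane-2,4-diylbis(oxy)]-7-oxabicyclo[4.1.0]hept-3-en-1-yl]-2-methylbut-2-enoate | CCCCC/C=C/C1=C(CO[Si](C)(C)C(C)(C)C)C3(O[C@@H](C)C[C@H](C)O3)[C@@H]2O[C@]2(C/C=C(\C)C(=O)OC(C)(C)C)C1=O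
F4 | step 11 | tert-butyl (E)-4-[(1S,6R)-4-{[(tert-butyldimethylsilyl)oxy]methyl}-3-[(E)-hept-1-enyl]-2,5-dioxo-7-oxabicyclo[4.1.0]hept-3-en-1-yl]-2-methylbut-2-enoate | CCCCC/C=C/C1=C(CO[Si](C)(C)C(C)(C)C)C(=O)[C@@H]2O[C@]2(C/C=C(\C)C(=O)OC(C)(C)C)C1=O
F5 | step 11 | tert-butyl (E)-4-[(1S,5S,6S)-4-{[(tert-butyldimethylsilyl)oxy]methyl}-3-[(E)-hept-1-enyl]-5-hydroxy-2-oxo-7-oxabicyclo[4.1.0]hept-3-en-1-yl]-2-methylbut-2-enoate | CCCCC/C=C/C1=C(CO[Si](C)(C)C(C)(C)C)[C@H](O)[C@@H]2O[C@]2(C/C=C(\C)C(=O)OC(C)(C)C)C1=O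
F6 | step 11 | (1S,5R,6S)-1-[(E)-4-tert-butoxy-3-methyl-4-oxobut-2-enyl]-4-{[(tert-butyldimethylsilyl)oxy]methyl}-3-[(E)-hept-1-enyl]-2-oxo-7-oxabicyclo[4.1.0]hept-3-en-5-yl 4-nitrobenzoate | CCCCC/C=C/C1=C(CO[Si](C)(C)C(C)(C)C)[C@@H](OC(=O)c3ccc(cc3)[N+](=O)[O-])[C@@H]2O[C@]2(C/C=C(\C)C(=O)OC(C)(C)C)C1=O
F7 | step 11 | tert-butyl (E)-4-[(1S,5R,6S)-4-{[(tert-butyldimethylsilyl)oxy]methyl}-3-[(E)-hept-1-enyl]-5-hydroxy-2-oxo-7-oxabicyclo[4.1.0]hept-3-en-1-yl]-2-methylbut-2-enoate | CCCCC/C=C/C1=C(CO[Si](C)(C)C(C)(C)C)[C@@H](O)[C@@H]2O[C@]2(C/C=C(\C)C(=O)OC(C)(C)C)C1=O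
F8 | step 6 | 7-bromo-6-{[(tert-butyldimethylsilyl)oxy]methyl}-5-methoxy-2,3-dihydro-1-benzofuran-2-ol (racemic lactol) | COc1cc2CC(O)Oc2c(Br)c1CO[Si](C)(C)C(C)(C)C
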